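**Remark (assumptions).** Prenyl means 3-methylbut-2-en-1-yl and allyl means prop-2-en-1-yl. The arylglyoxal 12 will be handled as its hydrate but is drawn and counted as the free keto aldehyde.

## Analysis of the target

The target 20 is a benzofuran (O1, C2, C3, C3a, C4 to C7, C7a). Its benzo ring (ring A) carries a free hydroxyl at C4, a prenyl group at C5 and a methoxy group at C6. Its furan ring carries a 2,4-dihydroxyphenyl group (ring B) at C2 and a formyl group at C3. There is no stereocentre, and the prenyl double bond has two identical methyl groups, so the problem is one of regiochemistry and chemoselectivity only. The sensitive groups are the aldehyde, the prenyl group beside the free 4-hydroxyl (acid closes this pair to a chroman, and oxidants or hydrogenation attack the alkene), and the electron-rich resorcinol ring B. The synthesis is hard for two reasons. The furan ring is fully substituted, with C3 wedged between the C2 aryl group and the peri oxygen at C4, so a late formylation at C3 would be crowded and would compete with ring B. Ring A is pentasubstituted with three oxygen atoms in three different states (O1 in the ring, O4 free, O6 methylated). The strategy rests on C3, which is bonded to three different fragments: C3a of ring A, the formyl carbon, and C2 bearing ring B. If C3 is the former aldehyde carbon of an arylglyoxal, all three bonds around it and the O1–C2 bond can be formed in one operation, with the formyl carbon arriving as a nitromethyl group. If O4 and O6 are both methyl ethers for the time being, the ring A building block is symmetric, and the two oxygens are told apart only at the end, when the formyl group sits beside O4 alone.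

## Retrosynthetic reasoning

**20 from 19.** The two O–allyl bonds on ring B are cut last. A free resorcinol would interfere with the base, the Lewis acid and the oxidation-level changes of the route. Allyl ethers survive amine, mild acid, methoxide, trivalent titanium and a magnesium Lewis acid. They are then removed by zerovalent palladium under near-neutral conditions that leave the aldehyde and the 4-hydroxyl/5-prenyl pair alone.

**19 from 18.** The O4–CH3 bond is cut. Writing O4 as a methyl ether makes the oxygen pattern of ring A symmetric, which is what removes every regiochemical question from the ring-forming step. The forward reaction has to cleave one of two aryl methyl ethers. Only O4 can form a chelate with the formyl oxygen (seven-membered, O=C–C3–C3a–C4–O), and only the 4-methoxy group is flanked on both sides and twisted out of the ring plane. This step is placed before the deallylation so that the last operation on the free polyphenol is the mildest one.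

**18 from 16.** The formyl carbon is traced back to a nitromethyl carbon (Nef reaction). The gain is that this carbon is a nucleophile when its bond to C3 is made and an aldehyde only afterwards. No electrophilic formylation of a crowded, electron-rich heterocycle is needed, and the position of the formyl group is fixed by construction.

**16 from 6, 12 and 13.** Three bonds are cut: C3a–C3, C3–CH2NO2 and O1–C2. C3 is the aldehyde carbon of glyoxal 12 and C2 its ketone carbon, which already carries ring B. Phenol 6 supplies O1 and C3a, and nitromethane 13 supplies the one-carbon unit. Cutting here breaks the fully substituted furan ring into three simple pieces, and 6 has two equivalent ortho carbons. The forward reaction must add 13 to the aldehyde and not the ketone, bond the phenol through carbon to the alkene carbon β to the nitro group, close the phenol oxygen onto the ketone, and keep the nitro group.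

**6 from 5, 2, 1 and 3.** The bond between the ring carbon flanked by the two methoxy groups and the prenyl CH2 is cut. Direct prenylation of 1 would go ortho to the hydroxyl. Directed lithiation of the silyl ether 2 gives the aryllithium 4 between the two methoxy groups, prenyl bromide 3 then gives 5, and desilylation gives 6.

**12 from 11, 9, 7 and 8.** The aldehyde carbon of 12 is the methyl carbon of the acetophenone 7. Both hydroxyls are allylated with 8 to give 9. The methyl group is then raised to the aldehyde level in two controlled operations, bromination through the silyl enol ether 10 to give 11 and Kornblum oxidation. A direct Riley oxidation of 9 was set aside because that oxidant also attacks allylic C–H bonds and would endanger the allyl ethers.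

## Alternatives that were turned down

**Alternative 1: formyl carbon delivered through a pterocarpene bridge.** The C3–CHO bond is cut, and the formyl carbon is traced to the O–CH2 bridge of 7,9-dimethoxy-8-prenyl-6H-benzofuro[3,2-c]chromen-3-yl pivalate A1. In the forward key step, acid condenses a one-carbon aldehyde with the 2'-hydroxyl of the 3-unsubstituted 2-arylbenzofuran A2 (4-(4,6-dimethoxy-5-prenylbenzofuran-2-yl)-3-hydroxyphenyl pivalate). The tethered oxocarbenium ion then attacks C3 and closes a six-membered ring. In its favour, the tether can reach only C3, and this kind of ring closure is well-established chemistry. On that point it is safer than the untested three-component step chosen here. Against it, A2 needs its own multistep synthesis. An acidic aldehyde condensation also meets the prenyl alkene (Prins addition) and the free C7 position of ring A. The bridge CH2 of A1 must then be oxidised exactly to the hemiacetal level, beside the allylic positions of the prenyl group and without running on to the lactone. The same O4 demethylation remains. The chosen strategy offers a shorter, convergent assembly in which the formyl carbon is already attached when the furan ring forms.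

**Alternative 2: ring A built on a furan by benzannulation.** Ring A is cut at C7–C7a, C4–C5, C6–C7 and C3a–C4. The forward key step is photolysis of the furyl diazomethyl ketone A4 (2-diazo-1-{5-[2,4-bis(methoxymethoxy)phenyl]-4-(1,3-dioxolan-2-yl)furan-2-yl}ethanone) with the methoxyalkyne A5 (1-methoxy-5-methylhex-4-en-1-yne). Wolff rearrangement, ketene–alkyne [2+2] addition, 4π ring opening and 6π closure should give 2-[2,4-bis(methoxymethoxy)phenyl]-3-(1,3-dioxolan-2-yl)-6-methoxy-5-prenylbenzofuran-4-ol A3. This route is clearly stronger on one point: O4 appears as a free hydroxyl and O6 as a methyl ether straight from the annulation, so no selective demethylation is needed. Against it, A4 is a tetrasubstituted furan that takes many steps to make, and A5 is a sensitive ynol ether. The photochemical cascade must run on a light-sensitive furan, and the 6π closure must occur at a furan carbon crowded by the neighbouring acetal. The final acidic removal of the acetal groups exposes the 4-hydroxyl/5-prenyl pair to chroman formation. The chosen strategy gives up the built-in differentiation of O4 and O6 but uses two simple aromatic fragments and no photochemistry, in about half the step count.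

**Alternative 3: isoflavone ring transposition.** The O1–C2 bond of the benzofuran is cut, which leads back to the isoflavone A7 (7-hydroxy-3-[6-hydroxy-2,4-dimethoxy-3-prenylphenyl]-4H-chromen-4-one). In the forward key step, a strong Brønsted acid in a fluorinated alcohol opens the pyranone at its O–C2 bond, and the phenol of the future ring A closes on the former C4 ketone. This should give 2-(2,4-dihydroxyphenyl)-4,6-dimethoxy-5-prenylbenzofuran-3-carbaldehyde A6. It is stronger than the chosen route in that A6 already has the aldehyde at the right oxidation level and free ring B phenols, so neither a Nef reaction nor a deprotection is needed. Against it, strong acid meets the trisubstituted prenyl alkene (protonation, solvent addition, Friedel–Crafts chemistry). The opened intermediate can also close back to A7. A7 itself needs a bond between C3 of a chromone and a doubly ortho-substituted, prenylated aryl group. The O4 demethylation is still required. The chosen strategy keeps the prenyl group away from strong acid and fixes the formyl position by bond construction instead of by a rearrangement equilibrium.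

Key step: step 7

## Route

Step 1
Reactants: 1 3,5-dimethoxyphenol
Product: 2 (3,5-dimethoxyphenoxy)tri(propan-2-yl)silane
Conditions: i-Pr3SiCl, imidazole, DMF, rt
Reagents that add atoms: chlorotri(propan-2-yl)silane, CC(C)[Si](Cl)(C(C)C)C(C)C
Why: Standard silylation of a phenol; the bulky triisopropylsilyl ether resists n-BuLi and is a poor directing group, which prepares the regioselective metalation of step 2.

Step 2
Reactants: 2 (3,5-dimethoxyphenoxy)tri(propan-2-yl)silane; 3 prenyl bromide (1-bromo-3-methylbut-2-ene)
Product: 5 [3,5-dimethoxy-4-(3-methylbut-2-en-1-yl)phenoxy]tri(propan-2-yl)silane, via aryllithium 4 (not isolated)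
Conditions: n-BuLi, TMEDA, THF, 0 °C; CuBr·SMe2 (10 mol %), then 3, −78 °C → rt
Reagents that add atoms: none
Why: Directed ortho-metalation: the carbon between the two methoxy groups is activated by both and is remote from the bulky silyloxy group, so lithiation should give 4; copper-catalysed allylic substitution then favours attack at the CH2 end of 3 (SN2) and should give the linear prenyl arene.

Step 3
Reactants: 5 [3,5-dimethoxy-4-(3-methylbut-2-en-1-yl)phenoxy]tri(propan-2-yl)silane
Product: 6 3,5-dimethoxy-4-(3-methylbut-2-en-1-yl)phenol
Conditions: Bu4NF, AcOH, THF, 0 °C → rt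
Reagents that add atoms: none
Why: Fluoride-induced cleavage of an aryl silyl ether; acetic acid buffers the phenoxide, and the prenyl group is inert to these conditions.

Step 4
Reactants: 7 1-(2,4-dihydroxyphenyl)ethan-1-one (2,4-dihydroxyacetophenone); 8 allyl bromide (3-bromoprop-1-ene)
Product: 9 1-[2,4-bis(prop-2-en-1-yloxy)phenyl]ethan-1-one
Conditions: 8 (2.5 equiv), K2CO3, DMF, 60 °C
Reagents that add atoms: none
Why: Williamson ether synthesis; excess 8 and warming are used because the 2-hydroxyl is hydrogen-bonded to the ketone, and 60 °C is far below the temperature of an aromatic Claisen rearrangement.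

Step 5
Reactants: 9 1-[2,4-bis(prop-2-en-1-yloxy)phenyl]ethan-1-one
Product: 11 2-bromo-1-[2,4-bis(prop-2-en-1-yloxy)phenyl]ethan-1-one, via trimethylsilyl enol ether 10 (not isolated)
Conditions: LiN(SiMe3)2, Me3SiCl, THF, −78 °C; then NBS, −78 → 0 °C
Reagents that add atoms: N-bromosuccinimide, O=C1CCC(=O)N1Br; chlorotrimethylsilane, C[Si](C)(C)Cl (its silyl group is found in 10 only)
Why: α-Bromination of a methyl ketone through its silyl enol ether; the enol double bond of 10 should react with NBS far faster than the monosubstituted allyl double bonds or the aryl ring, so bromine is placed on the methyl carbon only.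

Step 6
Reactants: 11 2-bromo-1-[2,4-bis(prop-2-en-1-yloxy)phenyl]ethan-1-one
Product: 12 2-[2,4-bis(prop-2-en-1-yloxy)phenyl]-2-oxoacetaldehyde
Conditions: DMSO, NaHCO3, rt → 40 °C
Reagents that add atoms: dimethyl sulfoxide, CS(C)=O
Why: Kornblum oxidation: the sulfoxide oxygen displaces bromide and the alkoxysulfonium salt loses dimethyl sulfide, which raises the carbon to the aldehyde level without any reagent that could attack the allyl ethers; 12 should be obtained as its hydrate.

Step 7
Reactants: 6 3,5-dimethoxy-4-(3-methylbut-2-en-1-yl)phenol; 12 2-[2,4-bis(prop-2-en-1-yloxy)phenyl]-2-oxoacetaldehyde; 13 nitromethane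
Product: 16 2-[2,4-bis(prop-2-en-1-yloxy)phenyl]-4,6-dimethoxy-5-(3-methylbut-2-en-1-yl)-3-(nitromethyl)-1-benzofuran, via nitroenone 14 (not isolated), via β-nitro ketone 15 (not isolated)
Conditions: 6 (1.0 equiv), 12 (1.1 equiv), 13 (1.2 equiv, added slowly), piperidine (0.2 equiv), AcOH (0.2 equiv), 4 Å MS, MeCN, 0 °C → rt; then TsOH·H2O (0.5 equiv), 50 °C
Reagents that add atoms: none
Why: Proposed new method: piperidinium acetate should condense 13 with the aldehyde carbon of 12 (Henry addition through the iminium ion, then loss of the amine) to give the β-nitroenone 14, in which the nitro group is the stronger acceptor, so the carbon next to the ketone is the electrophilic site. The phloroglucinol-type phenol 6 should add there through one of its two equivalent ortho carbons (Friedel–Crafts conjugate addition, O-addition being reversible) and form C3a–C3 in the racemic β-nitro ketone 15; the other order of events (phenol addition to the aldehyde, ortho-quinone methide, nitronate addition) leads to the same 15. Acid then closes the phenol oxygen onto the aryl ketone (5-exo-trig, O1–C2), and loss of water from the hemiketal aromatises the furan and erases the only stereocentre, so no stereocontrol is needed. The closest known reaction type is the three-component condensation of arylglyoxals, phenols and carbon acids such as Meldrum's acid (amine, then acid) to 2-aryl-3-substituted benzofurans; nitromethane as the carbon acid is the untested element. The step needs aldehyde-over-ketone selectivity (the ketone is deactivated by its 2,4-dialkoxyaryl group and hindered by the ortho ether), C- over O-attack and addition β to the nitro group, all of which follow from the electronic factors just named, and ring A raises no regiochemical question because 6 is symmetric. Catalytic buffered amine and prompt acidification are chosen to prevent loss of nitrous acid from 15, and the prenyl group has no free ortho hydroxyl at this stage, so mild acid should not cyclise it.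

Step 8
Reactants: 16 2-[2,4-bis(prop-2-en-1-yloxy)phenyl]-4,6-dimethoxy-5-(3-methylbut-2-en-1-yl)-3-(nitromethyl)-1-benzofuran
Product: 18 2-[2,4-bis(prop-2-en-1-yloxy)phenyl]-4,6-dimethoxy-5-(3-methylbut-2-en-1-yl)-1-benzofuran-3-carbaldehyde, via sodium nitronate 17 (not isolated)
Conditions: NaOMe, MeOH–THF, 0 °C; then aq. TiCl3, NH4OAc (pH 5–6), 0 °C → rt
Reagents that add atoms: water, O; sodium methoxide, C[O-].[Na+] (its sodium ion is found in 17 only)
Why: Nef reaction in its reductive form: trivalent titanium reduces the nitronate through the oxime to the imine, which hydrolyses to the aldehyde at pH 5–6; no oxidant or strong acid is present, so the prenyl and allyl groups should survive and the aldehyde cannot be over-oxidised.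

Step 9
Reactants: 18 2-[2,4-bis(prop-2-en-1-yloxy)phenyl]-4,6-dimethoxy-5-(3-methylbut-2-en-1-yl)-1-benzofuran-3-carbaldehyde
Product: 19 2-[2,4-bis(prop-2-en-1-yloxy)phenyl]-4-hydroxy-6-methoxy-5-(3-methylbut-2-en-1-yl)-1-benzofuran-3-carbaldehyde
Conditions: MgI2·OEt2 (3 equiv), toluene, 60 °C
Reagents that add atoms: none
Why: Chelation-assisted ether cleavage: magnesium bound to the formyl oxygen can reach only the 4-methoxy oxygen (seven-membered chelate), and iodide then removes that methyl group by SN2; the 4-methoxy group is also the one twisted out of plane by its two neighbours, while the 6-methoxy group and the allyl ethers have no carbonyl within reach.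

Step 10
Reactants: 19 2-[2,4-bis(prop-2-en-1-yloxy)phenyl]-4-hydroxy-6-methoxy-5-(3-methylbut-2-en-1-yl)-1-benzofuran-3-carbaldehyde
Product: 20 2-(2,4-dihydroxyphenyl)-4-hydroxy-6-methoxy-5-(3-methylbut-2-en-1-yl)-1-benzofuran-3-carbaldehyde
Conditions: Pd(PPh3)4 (5 mol %), morpholine, THF, rt
Reagents that add atoms: none
Why: Tsuji–Trost deallylation: zerovalent palladium ionises the aryl allyl ethers to π-allyl complexes that morpholine captures; the C-bound prenyl group has no leaving group, and the near-neutral conditions should spare the aldehyde and the 4-hydroxyl/5-prenyl pair.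

## Compound list

1 | 3,5-dimethoxyphenol | COc1cc(O)cc(OC)c1 | starting material
2 | (3,5-dimethoxyphenoxy)tri(propan-2-yl)silane | COc1cc(O[Si](C(C)C)(C(C)C)C(C)C)cc(OC)c1 | intermediate
3 | prenyl bromide (1-bromo-3-methylbut-2-ene) | CC(C)=CCBr | starting material
4 | [2,6-dimethoxy-4-{[tri(propan-2-yl)silyl]oxy}phenyl]lithium | [Li]c1c(OC)cc(O[Si](C(C)C)(C(C)C)C(C)C)cc1OC | intermediate (not isolated)
5 | [3,5-dimethoxy-4-(3-methylbut-2-en-1-yl)phenoxy]tri(propan-2-yl)silane | COc1cc(O[Si](C(C)C)(C(C)C)C(C)C)cc(OC)c1CC=C(C)C | intermediate
6 | 3,5-dimethoxy-4-(3-methylbut-2-en-1-yl)phenol | COc1cc(O)cc(OC)c1CC=C(C)C | intermediate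
7 | 1-(2,4-dihydroxyphenyl)ethan-1-one | CC(=O)c1ccc(O)cc1O | starting material
8 | allyl bromide (3-bromoprop-1-ene) | C=CCBr | starting material
9 | 1-[2,4-bis(prop-2-en-1-yloxy)phenyl]ethan-1-one | CC(=O)c1ccc(OCC=C)cc1OCC=C | intermediate
10 | {1-[2,4-bis(prop-2-en-1-yloxy)phenyl]ethenyl}oxy(trimethyl)silane | C=C(O[Si](C)(C)C)c1ccc(OCC=C)cc1OCC=C | intermediate (not isolated)
11 | 2-bromo-1-[2,4-bis(prop-2-en-1-yloxy)phenyl]ethan-1-one | O=C(CBr)c1ccc(OCC=C)cc1OCC=C | intermediate
12 | 2-[2,4-bis(prop-2-en-1-yloxy)phenyl]-2-oxoacetaldehyde | O=CC(=O)c1ccc(OCC=C)cc1OCC=C | intermediate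
13 | nitromethane | C[N+](=O)[O-] | starting material
14 | (2E)-1-[2,4-bis(prop-2-en-1-yloxy)phenyl]-3-nitroprop-2-en-1-one | O=C(/C=C/[N+](=O)[O-])c1ccc(OCC=C)cc1OCC=C | intermediate (not isolated)
15 | rac-1-[2,4-bis(prop-2-en-1-yloxy)phenyl]-2-[6-hydroxy-2,4-dimethoxy-3-(3-methylbut-2-en-1-yl)phenyl]-3-nitropropan-1-one | O=C(c1ccc(OCC=C)cc1OCC=C)C(C[N+](=O)[O-])c1c(O)cc(OC)c(CC=C(C)C)c1OC | intermediate (not isolated)
16 | 2-[2,4-bis(prop-2-en-1-yloxy)phenyl]-4,6-dimethoxy-5-(3-methylbut-2-en-1-yl)-3-(nitromethyl)-1-benzofuran | C=CCOc1ccc(-c2oc3cc(OC)c(CC=C(C)C)c(OC)c3c2C[N+](=O)[O-])c(OCC=C)c1 | intermediate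
17 | sodium aci-nitronate of 16 | C=CCOc1ccc(-c2oc3cc(OC)c(CC=C(C)C)c(OC)c3c2C=[N+]([O-])[O-])c(OCC=C)c1.[Na+] | intermediate (not isolated)
18 | 2-[2,4-bis(prop-2-en-1-yloxy)phenyl]-4,6-dimethoxy-5-(3-methylbut-2-en-1-yl)-1-benzofuran-3-carbaldehyde | C=CCOc1ccc(-c2oc3cc(OC)c(CC=C(C)C)c(OC)c3c2C=O)c(OCC=C)c1 | intermediate
19 | 2-[2,4-bis(prop-2-en-1-yloxy)phenyl]-4-hydroxy-6-methoxy-5-(3-methylbut-2-en-1-yl)-1-benzofuran-3-carbaldehyde | C=CCOc1ccc(-c2oc3cc(OC)c(CC=C(C)C)c(O)c3c2C=O)c(OCC=C)c1 | intermediate
20 | 2-(2,4-dihydroxyphenyl)-4-hydroxy-6-methoxy-5-(3-methylbut-2-en-1-yl)-1-benzofuran-3-carbaldehyde | COc1cc2oc(-c3ccc(O)cc3O)c(C=O)c2c(O)c1CC=C(C)C | target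

## Step count and least certain steps

Total: 10 steps. Longest linear sequence: 7 steps (steps 1, 2, 3, 7, 8, 9, 10, or equally steps 4, 5, 6, 7, 8, 9, 10).

**Step 7 (key step, Proposed new method).** The most likely failure is that the three components do not all converge on 15. A second molecule of 13 may add to 14. The secondary amine may be captured by 12 and 6 in a Mannich-type adduct. Or 15 may lose nitrous acid under base (E1cB through the ketone enolate) before the furan ring closes. Each of these processes loses the nitromethyl group or consumes 12. The fallback separates the events into known reactions and sets out from 12 and 13. A Henry addition with catalytic Et3N in THF at 0 °C should give the nitro alcohol rac-1-[2,4-bis(prop-2-en-1-yloxy)phenyl]-2-hydroxy-3-nitropropan-1-one F1. Mesylation and elimination (MsCl, Et3N, CH2Cl2, −20 °C) should give 14, now isolated. Phenol 6 is then added to isolated 14 without base in toluene (Friedel–Crafts conjugate addition of an electron-rich phenol to a nitroalkene, with a hydrogen-bond donor catalyst if needed) to give isolated 15. Treatment with TsOH·H2O in toluene at 50 °C returns to the route at 16.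

**Step 9.** The most likely failure is poor discrimination between the two methoxy groups, or no cleavage at all, because the chelate is seven-membered and weaker than that of an ortho-acyl anisole. A second risk is cyclisation of the liberated 4-hydroxyl onto the prenyl double bond during an acidic work-up. The fallback changes the order of the end game and the kind of Lewis acid. It sets out from 18, which is first deallylated (Pd(PPh3)4, morpholine, THF) to 2-(2,4-dihydroxyphenyl)-4,6-dimethoxy-5-(3-methylbut-2-en-1-yl)-1-benzofuran-3-carbaldehyde F2. With no allyl ether left to rearrange, BCl3 in CH2Cl2 at −78 → −20 °C is then used; it binds the formyl oxygen covalently and should cleave the neighbouring methyl ether. This returns to the route at 20.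

**Step 8.** The most likely failure is stalling at the oxime stage, or slow hydrolysis of the hindered imine, so that nitrogen is retained; the benzylic nitronate may also couple with itself under base. The fallback sets out from 16 and isolates the oxime. Reduction of the nitro group with SnCl2·2H2O, PhSH and Et3N in MeCN should give (E)-1-{2-[2,4-bis(prop-2-en-1-yloxy)phenyl]-4,6-dimethoxy-5-(3-methylbut-2-en-1-yl)-1-benzofuran-3-yl}-N-hydroxymethanimine F3. Exchange of the oxime with aqueous glyoxylic acid in THF then returns to the route at 18.

**Step 2.** The most likely failure is attack at the tertiary end of 3 (SN2′), which gives the 1,1-dimethylallyl isomer. A second risk is partial lithiation next to the silyloxy group followed by silyl migration to carbon. The fallback sets out from 2 through 4. The aryllithium 4 is trapped with allyl bromide 8, for which both modes of attack give the same product, [3,5-dimethoxy-4-(prop-2-en-1-yl)phenoxy]tri(propan-2-yl)silane F4. Cross-metathesis of F4 with 2-methylbut-2-ene and the second-generation Grubbs catalyst (CH2Cl2, 40 °C) then returns to the route at 5.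

## Further compounds

F1 | step 7 | rac-1-[2,4-bis(prop-2-en-1-yloxy)phenyl]-2-hydroxy-3-nitropropan-1-one | O=C(C(O)C[N+](=O)[O-])c1ccc(OCC=C)cc1OCC=C
F2 | step 9 | 2-(2,4-dihydroxyphenyl)-4,6-dimethoxy-5-(3-methylbut-2-en-1-yl)-1-benzofuran-3-carbaldehyde | COc1cc2oc(-c3ccc(O)cc3O)c(C=O)c2c(OC)c1CC=C(C)C
F3 | step 8 | (E)-1-{2-[2,4-bis(prop-2-en-1-yloxy)phenyl]-4,6-dimethoxy-5-(3-methylbut-2-en-1-yl)-1-benzofuran-3-yl}-N-hydroxymethanimine | C=CCOc1ccc(-c2oc3cc(OC)c(CC=C(C)C)c(OC)c3c2/C=N/O)c(OCC=C)c1
F4 | step 2 | [3,5-dimethoxy-4-(prop-2-en-1-yl)phenoxy]tri(propan-2-yl)silane | C=CCc1c(OC)cc(O[Si](C(C)C)(C(C)C)C(C)C)cc1OC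
A1 | alternative 1 | 7,9-dimethoxy-8-prenyl-6H-benzofuro[3,2-c]chromen-3-yl pivalate | COc1cc2oc3-c4ccc(OC(=O)C(C)(C)C)cc4OCc3c2c(OC)c1CC=C(C)C
A2 | alternative 1 | 4-(4,6-dimethoxy-5-prenylbenzofuran-2-yl)-3-hydroxyphenyl pivalate | COc1cc2oc(-c3ccc(OC(=O)C(C)(C)C)cc3O)cc2c(OC)c1CC=C(C)C
A3 | alternative 2 | 2-[2,4-bis(methoxymethoxy)phenyl]-3-(1,3-dioxolan-2-yl)-6-methoxy-5-prenylbenzofuran-4-ol | COc1cc2oc(-c3ccc(OCOC)cc3OCOC)c(C3OCCO3)c2c(O)c1CC=C(C)C
A4 | alternative 2 | 2-diazo-1-{5-[2,4-bis(methoxymethoxy)phenyl]-4-(1,3-dioxolan-2-yl)furan-2-yl}ethanone | [N-]=[N+]=CC(=O)c1cc(C2OCCO2)c(-c2ccc(OCOC)cc2OCOC)o1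
A5 | alternative 2 | 1-methoxy-5-methylhex-4-en-1-yne | COC#CCC=C(C)C
A6 | alternative 3 | 2-(2,4-dihydroxyphenyl)-4,6-dimethoxy-5-prenylbenzofuran-3-carbaldehyde | COc1cc2oc(-c3ccc(O)cc3O)c(C=O)c2c(OC)c1CC=C(C)C
A7 | alternative 3 | 7-hydroxy-3-[6-hydroxy-2,4-dimethoxy-3-prenylphenyl]-4H-chromen-4-one | O=c1c(-c2c(O)cc(OC)c(CC=C(C)C)c2OC)coc2cc(O)ccc12
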